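The oxane ring (O1, C2 bearing the acrylic acid, C5 bearing the side chain, C6) is traced back to a seven-membered lactone. The feature used is that O1 sits between the unsubstituted C6 methylene and C2, and that C2 carries an exocyclic carbon at the carboxyl oxidation level. In a 3-chloro-6-alkyloxepan-2-one this carbon is still the ring carbonyl: methoxide cleaves the acyl–oxygen bond, the freed C6 alkoxide displaces chloride at C2, and the ring contracts from seven to six members while C2 equilibrates to the trans-2,5 ester. The chlorolactone comes from Baeyer–Villiger oxidation of an organocatalytically built chlorocyclohexanone; alkyne methoxycarbonylation and a Nozaki–Hiyama–Kishi coupling complete the skeleton.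

Key step: step 5

Remark on the chemistry: (5E)-geranylacetone is taken as purchasable in isomerically pure form; the sense of induction of the pyrrolidine catalyst (step 2) and of the chromium ligand (step 10) is assigned by analogy and would be verified on the first run.

Step 1
Reactants: 1 pent-4-en-1-yl acetate; 2 (E)-but-2-enal (crotonaldehyde)
Product: 3 (4E)-6-oxohex-4-en-1-yl acetate
Conditions: (H2IMes)(PCy3)Cl2Ru=CHPh (second-generation Grubbs catalyst, 2 mol%), excess 2, CH2Cl2, 40 °C
Reagents that add atoms: none
Why: Olefin cross-metathesis of the terminal alkene with excess crotonaldehyde should give the conjugated enal with the thermodynamically preferred E geometry, propene being lost and the acetate being inert.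

Step 2
Reactants: 3 (4E)-6-oxohex-4-en-1-yl acetate; 4 tert-butyl 3-oxobutanoate
Product: 7 (5S)-5-(3-acetoxypropyl)cyclohex-2-en-1-one, via Michael adduct 5 (not isolated), via cyclohexenone tert-butyl ester 6 (not isolated)
Conditions: (R)-2-{bis[3,5-bis(trifluoromethyl)phenyl](trimethylsilyloxy)methyl}pyrrolidine (10 mol%), toluene, rt; then p-TsOH·H2O (20 mol%), 80 °C
Reagents that add atoms: none
Why: Iminium-catalysed Michael addition of the β-keto ester to the enal, in which the bulky silyloxydiarylmethyl group of the (R)-pyrrolidine shields one face of the E-iminium so that the C–C bond forms on the open face and sets the (S)-stereocentre (the future C5 of the oxane), is followed on acid treatment by intramolecular aldol condensation of the methyl ketone onto the aldehyde and by loss of 2-methylpropene and CO2 from the tert-butyl β-keto ester (Robinson-type annulation with decarboxylation).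

Step 3
Reactants: 7 (5S)-5-(3-acetoxypropyl)cyclohex-2-en-1-one
Product: 9 (5S)-5-(3-acetoxypropyl)-2-chlorocyclohexan-1-one as a mixture of C2 epimers, via lithium enolate 8 (not isolated)
Conditions: LiBH(s-Bu)3, THF, −78 °C; then N-chlorosuccinimide, −78 → 0 °C; NH4Cl (aq)
Reagents that add atoms: N-chlorosuccinimide, O=C1CCC(=O)N1Cl
Why: Conjugate (1,4) reduction of the β-unsubstituted enone by the hindered borohydride generates regiospecifically the enolate on the side remote from the stereocentre, and electrophilic chlorination of this enolate places chlorine at C2 only, the configuration of the C–Cl carbon being uncontrolled because it is erased later.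

Step 4
Reactants: 9 (5S)-5-(3-acetoxypropyl)-2-chlorocyclohexan-1-one
Product: 10 3-[(3S)-6-chloro-7-oxooxepan-3-yl]propyl acetate
Conditions: mCPBA, CH2Cl2, rt
Reagents that add atoms: 3-chloroperoxybenzoic acid (mCPBA), OOC(=O)c1cccc(Cl)c1
Why: Baeyer–Villiger oxidation, in which the chlorine-bearing α-carbon is deactivated as a migrating group so that the CH2 next to the stereocentre migrates and oxygen is inserted between it and the carbonyl carbon, should expand the carbocycle to the seven-membered α-chloro lactone without touching the stereocentre.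

Step 5
Reactants: 10 3-[(3S)-6-chloro-7-oxooxepan-3-yl]propyl acetate
Product: 13 methyl (2R,5S)-5-(3-hydroxypropyl)oxane-2-carboxylate, via hydroxy chloro ester 11 (not isolated), via oxane ester acetate 12 (not isolated)
Conditions: NaOMe, MeOH, 0 → 50 °C; NH4Cl (aq)
Reagents that add atoms: sodium methoxide, C[O-].[Na+]
Why: Methoxide adds to the lactone carbonyl and cleaves the acyl–oxygen bond, so the former ring oxygen is released as the C6 alkoxide while the carbonyl carbon becomes a methyl ester still attached to the chlorine-bearing C2. The alkoxide then displaces chloride at C2 in an intramolecular Williamson substitution (6-exo-tet closure of the oxane), so the seven-membered ring O1–C(=O)–C2…C6 contracts to the six-membered ring O1–C2…C6 with the carbonyl carbon extruded as the exocyclic ester. The closest known reaction type is the alkoxide-induced ring contraction of α-halo and α-sulfonyloxy lactones to cyclic ether 2-carboxylates. The new stereocentre C2 is controlled thermodynamically: methoxide epimerises the α-alkoxy ester, so both chloride epimers should converge on the trans isomer with the C2 ester and the C5 side chain both equatorial, while C5 is not touched. The step needs substitution to outrun E2 loss of HCl and intermolecular attack of methoxide at C2, which the six-membered cyclic transition state and the carbonyl-activated secondary chloride favour. The side-chain acetate is removed by transesterification in the same flask.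

Step 6
Reactants: 13 methyl (2R,5S)-5-(3-hydroxypropyl)oxane-2-carboxylate
Product: 15 3-[(3S,6R)-6-ethynyloxan-3-yl]propan-1-ol, via oxane-2-carbaldehyde 14 (not isolated)
Conditions: i-Bu2AlH (2.2 equiv), CH2Cl2, −78 °C; then MeOH, K2CO3, dimethyl (1-diazo-2-oxopropyl)phosphonate, −78 °C → rt
Reagents that add atoms: dimethyl (1-diazo-2-oxopropyl)phosphonate, CC(=O)C(=[N+]=[N-])P(=O)(OC)OC
Why: The α-alkoxy methyl ester is reduced at −78 °C only to the aluminium hemiacetal, which on methanolysis releases aldehyde 14 for Seyferth–Gilbert homologation to the terminal alkyne, the carbonate base equilibrating the α-oxy aldehyde towards the equatorial trans epimer before the alkyne fixes C2.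

Step 7
Reactants: 15 3-[(3S,6R)-6-ethynyloxan-3-yl]propan-1-ol
Product: 16 methyl 2-[(2R,5S)-5-(3-hydroxypropyl)oxan-2-yl]prop-2-enoate
Conditions: Pd(OAc)2 (2 mol%), 2-(diphenylphosphino)pyridine, MeSO3H (cat.), CO (10 bar), MeOH, 50 °C
Reagents that add atoms: carbon monoxide, [C-]#[O+]; methanol, CO
Why: Palladium-catalysed alkoxycarbonylation (hydroesterification) of the terminal alkyne with the pyridylphosphine ligand and an acid co-catalyst should deliver the carbomethoxy group to the internal alkyne carbon (Markovnikov), giving the 2-substituted acrylate directly while the ring stereocentres and the free alcohol are untouched.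

Step 8
Reactants: 16 methyl 2-[(2R,5S)-5-(3-hydroxypropyl)oxan-2-yl]prop-2-enoate
Product: 17 methyl 2-[(2R,5R)-5-(3-oxopropyl)oxan-2-yl]prop-2-enoate
Conditions: Dess–Martin periodinane, CH2Cl2, 0 °C → rt
Reagents that add atoms: none
Why: Dess–Martin oxidation should convert the primary alcohol into the aldehyde under neutral conditions that leave the acrylate and the two ring stereocentres alone (the C5 descriptor changes only because the priorities change).

Step 9
Reactants: 18 (5E)-6,10-dimethylundeca-5,9-dien-2-one (geranylacetone)
Product: 20 (5E)-6,10-dimethylundeca-1,5,9-trien-2-yl trifluoromethanesulfonate, via potassium enolate 19 (not isolated)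
Conditions: KN(SiMe3)2, THF, −78 °C; then PhNTf2, −78 °C → 0 °C; NH4Cl (aq)
Reagents that add atoms: N-phenylbis(trifluoromethanesulfonimide), O=S(=O)(N(c1ccccc1)S(=O)(=O)C(F)(F)F)C(F)(F)F
Why: Kinetic deprotonation of the methyl ketone at the methyl group by the hindered amide at −78 °C followed by O-sulfonylation (enol triflate formation) should give the 2-triflyloxy-1-alkene without touching the trisubstituted alkenes.

Step 10
Reactants: 17 methyl 2-[(2R,5R)-5-(3-oxopropyl)oxan-2-yl]prop-2-enoate; 20 (5E)-6,10-dimethylundeca-1,5,9-trien-2-yl trifluoromethanesulfonate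
Product: 21 methyl 2-[(2R,5S)-5-[(3R,7E)-3-hydroxy-8,12-dimethyl-4-methylidenetrideca-7,11-dien-1-yl]oxan-2-yl]prop-2-enoate
Conditions: CrCl2 (3 equiv), (S)-N-[2-(4-isopropyl-4,5-dihydro-1,3-oxazol-2-yl)-6-methylphenyl]methanesulfonamide (3.3 equiv), Et3N, NiCl2 (cat.), THF, rt; aqueous work-up
Reagents that add atoms: none
Why: In this Nozaki–Hiyama–Kishi coupling zerovalent nickel formed in situ inserts into the C–OTf bond, transmetallation gives an alkenylchromium species that adds only to the aldehyde (acrylate ester and alkenes inert), and the chiral sulfonamide–oxazoline ligand on chromium differentiates the aldehyde faces so that the (R)-carbinol should predominate, the remote ring stereocentres exerting no bias (the antipodal ligand is used if the sense proves opposite).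

Step 11
Reactants: 21 methyl 2-[(2R,5S)-5-[(3R,7E)-3-hydroxy-8,12-dimethyl-4-methylidenetrideca-7,11-dien-1-yl]oxan-2-yl]prop-2-enoate
Product: 22 2-[(2R,5S)-5-[(3R,7E)-3-hydroxy-8,12-dimethyl-4-methylidenetrideca-7,11-dien-1-yl]oxan-2-yl]prop-2-enoic acid
Conditions: LiOH, THF–MeOH–H2O, rt; then 1 M HCl to pH 3
Reagents that add atoms: lithium hydroxide, [Li+].[OH-]
Why: Saponification of the methyl ester followed by mild acidification should free the acrylic acid, the 2-substituted acrylate being a poor Michael acceptor for hydroxide and no stereocentre being epimerisable under these conditions.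

Compound list
1 | pent-4-en-1-yl acetate | CC(=O)OCCCC=C | starting material
2 | (E)-but-2-enal (crotonaldehyde) | C/C=C/C=O | starting material
3 | (4E)-6-oxohex-4-en-1-yl acetate | CC(=O)OCCC/C=C/C=O | intermediate
4 | tert-butyl 3-oxobutanoate | CC(=O)CC(=O)OC(C)(C)C | starting material
5 | tert-butyl (3S)-2-acetyl-3-(3-acetoxypropyl)-5-oxopentanoate (Michael adduct, C2 epimers, not isolated) | CC(=O)C(C(=O)OC(C)(C)C)[C@@H](CCCOC(C)=O)CC=O | intermediate
6 | tert-butyl (6S)-6-(3-acetoxypropyl)-2-oxocyclohex-3-ene-1-carboxylate (C1 epimers, not isolated) | O=C1C=CC[C@H](CCCOC(C)=O)C1C(=O)OC(C)(C)C | intermediate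
7 | (5S)-5-(3-acetoxypropyl)cyclohex-2-en-1-one | O=C1C=CC[C@H](CCCOC(C)=O)C1 | intermediate
8 | lithium 5-(3-acetoxypropyl)cyclohex-1-en-1-olate (side-chain stereocentre as in 7, not isolated) | [Li]OC1=CCC[C@H](CCCOC(C)=O)C1 | intermediate
9 | (5S)-5-(3-acetoxypropyl)-2-chlorocyclohexan-1-one (C2 epimers) | O=C1C(Cl)CC[C@H](CCCOC(C)=O)C1 | intermediate
10 | 3-[(3S)-6-chloro-7-oxooxepan-3-yl]propyl acetate (C6 epimers) | O=C1OC[C@@H](CCCOC(C)=O)CCC1Cl | intermediate
11 | methyl (5S)-5-(3-acetoxypropyl)-2-chloro-6-hydroxyhexanoate (present as its sodium alkoxide, not isolated) | COC(=O)C(Cl)CC[C@H](CCCOC(C)=O)CO | intermediate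
12 | methyl (5S)-5-(3-acetoxypropyl)oxane-2-carboxylate (C2 epimers, not isolated) | COC(=O)C1CC[C@H](CCCOC(C)=O)CO1 | intermediate
13 | methyl (2R,5S)-5-(3-hydroxypropyl)oxane-2-carboxylate | OCCC[C@H]1CC[C@H](C(=O)OC)OC1 | intermediate
14 | (2R,5S)-5-(3-hydroxypropyl)oxane-2-carbaldehyde (not isolated) | OCCC[C@H]1CC[C@H](C=O)OC1 | intermediate
15 | 3-[(3S,6R)-6-ethynyloxan-3-yl]propan-1-ol | OCCC[C@H]1CC[C@H](C#C)OC1 | intermediate
16 | methyl 2-[(2R,5S)-5-(3-hydroxypropyl)oxan-2-yl]prop-2-enoate | OCCC[C@H]1CC[C@H](C(=C)C(=O)OC)OC1 | intermediate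
17 | methyl 2-[(2R,5R)-5-(3-oxopropyl)oxan-2-yl]prop-2-enoate | O=CCC[C@H]1CC[C@H](C(=C)C(=O)OC)OC1 | intermediate
18 | (5E)-6,10-dimethylundeca-5,9-dien-2-one (geranylacetone) | CC(=O)CC/C=C(\C)CCC=C(C)C | starting material
19 | potassium (5E)-6,10-dimethylundeca-1,5,9-trien-2-olate (not isolated) | [K]OC(=C)CC/C=C(\C)CCC=C(C)C | intermediate
20 | (5E)-6,10-dimethylundeca-1,5,9-trien-2-yl trifluoromethanesulfonate | C=C(OS(=O)(=O)C(F)(F)F)CC/C=C(\C)CCC=C(C)C | intermediate
21 | methyl 2-[(2R,5S)-5-[(3R,7E)-3-hydroxy-8,12-dimethyl-4-methylidenetrideca-7,11-dien-1-yl]oxan-2-yl]prop-2-enoate | C=C(CC/C=C(\C)CCC=C(C)C)[C@H](O)CC[C@H]1CC[C@H](C(=C)C(=O)OC)OC1 | intermediate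
22 | 2-[(2R,5S)-5-[(3R,7E)-3-hydroxy-8,12-dimethyl-4-methylidenetrideca-7,11-dien-1-yl]oxan-2-yl]prop-2-enoic acid | C=C(CC/C=C(\C)CCC=C(C)C)[C@H](O)CC[C@H]1CC[C@H](C(=C)C(=O)O)OC1 | target

Total step count: 11. Longest linear sequence: 10 steps (steps 1 to 8, then 10 and 11, from pent-4-en-1-yl acetate); step 9 is the one-step side branch.

Steps most likely to fail

Step 5 (key step). E2 loss of HCl from the α-chloro ester or oligomeric transesterification may compete with ring closure, and equilibration at C2 may remain incomplete. The fallback sets out from 10. Saponification of lactone and acetate with LiOH in THF–H2O (0 → 60 °C) gives the 2-chloro-6-alkoxide carboxylate, which cannot eliminate through an ester enolate and should close the ring, still as a contraction of the opened lactone. Acidification gives (5S)-5-(3-hydroxypropyl)oxane-2-carboxylic acid F1 as C2 epimers. Fischer esterification (MeOH, AcCl) gives 13 together with its C2 epimer methyl (2S,5S)-5-(3-hydroxypropyl)oxane-2-carboxylate F2, and NaOMe in refluxing MeOH equilibrates F2 into 13, where the route is rejoined.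

Step 4. Oxidation of the deactivated α-chloro ketone may be sluggish, and partial migration of the chlorine-bearing carbon would give the wrong lactone. The fallback sets out from 7 and introduces chlorine only after ring expansion. Hydrogenation (H2, Pd/C, EtOAc) gives 3-[(1R)-3-oxocyclohexyl]propyl acetate F3. Baeyer–Villiger oxidation with mCPBA, now fast, gives 3-[(3R)-7-oxooxepan-3-yl]propyl acetate F4 beside its regioisomer 3-[(4S)-2-oxooxepan-4-yl]propyl acetate F5, which is removed by chromatography. Chlorination of the lactone enolate of F4 (LiN(SiMe3)2, THF, −78 °C; then N-chlorosuccinimide) comes back to the route at 10.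

Step 10. Facial discrimination of the aldehyde by the chromium ligand may be poor or of the wrong sense. The fallback sets out from 17 and 20. Ligand-free coupling (CrCl2, cat. NiCl2, DMF, rt) gives 21 together with its carbinol epimer methyl 2-[(2R,5S)-5-[(3S,7E)-3-hydroxy-8,12-dimethyl-4-methylidenetrideca-7,11-dien-1-yl]oxan-2-yl]prop-2-enoate F6. Dess–Martin oxidation of the mixture gives the enone methyl 2-[(2R,5R)-5-[(7E)-8,12-dimethyl-4-methylidene-3-oxotrideca-7,11-dien-1-yl]oxan-2-yl]prop-2-enoate F7. Corey–Bakshi–Shibata reduction with the (S)-2-methyl-oxazaborolidine and catecholborane (toluene, −78 °C), in which the alkenyl group acts as the large substituent, should return the (R)-alcohol 21.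

Further compounds
F1 | step 5 | (5S)-5-(3-hydroxypropyl)oxane-2-carboxylic acid (C2 epimers) | OCCC[C@H]1CCC(C(=O)O)OC1
F2 | step 5 | methyl (2S,5S)-5-(3-hydroxypropyl)oxane-2-carboxylate | OCCC[C@H]1CC[C@@H](C(=O)OC)OC1
F3 | step 4 | 3-[(1R)-3-oxocyclohexyl]propyl acetate | O=C1CCC[C@H](CCCOC(C)=O)C1
F4 | step 4 | 3-[(3R)-7-oxooxepan-3-yl]propyl acetate | O=C1OC[C@@H](CCCOC(C)=O)CCC1
F5 | step 4 | 3-[(4S)-2-oxooxepan-4-yl]propyl acetate | O=C1OCCC[C@H](CCCOC(C)=O)C1
F6 | step 10 | methyl 2-[(2R,5S)-5-[(3S,7E)-3-hydroxy-8,12-dimethyl-4-methylidenetrideca-7,11-dien-1-yl]oxan-2-yl]prop-2-enoate | C=C(CC/C=C(\C)CCC=C(C)C)[C@@H](O)CC[C@H]1CC[C@H](C(=C)C(=O)OC)OC1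
F7 | step 10 | methyl 2-[(2R,5R)-5-[(7E)-8,12-dimethyl-4-methylidene-3-oxotrideca-7,11-dien-1-yl]oxan-2-yl]prop-2-enoate | C=C(CC/C=C(\C)CCC=C(C)C)C(=O)CC[C@H]1CC[C@H](C(=C)C(=O)OC)OC1
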